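## Retrosynthetic overview

1. Feature: ring B (C5–C10), with C17 on C8 and the C4/C18/C19 unit on C5, is the complete ten-carbon skeleton of (S)-carvone. The carbonyl carbon is C9, the ring stereocentre is C5, the isopropenyl carbon is C4, and its =CH2 is C18, the carbon that carries the acetate.
2. Late disconnections: the C18 acetate, then C12–C13 (B-alkyl Suzuki–Miyaura coupling with chloroprene), then C11=C12 (Wittig reaction, which supplies C12). A bicyclic C11 alcohol remains.
3. Ring B oxygens: 6-OH and 8-OH come from a 7-ene by way of the 7-en-6-one, its epoxide and electron-transfer reduction. C11 and H9 come from the C9 ketone by way of a spiro vinyl oxirane and palladium–formate hydrogenolysis.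
4. Ring A is opened at C3–C4. A domino Heck cyclization/borylation of a (Z)-alkenyl iodide onto the isopropenyl group makes C3–C4, quaternary C4 and the C18–B bond in one operation.
5. Ring order: ring B is bought and ring A is closed in step 6. C10 is set beforehand by two enolate alkylations of carvone (MeI gives C20, (Z)-3-iodoallyl bromide gives C1–C3).

Key step: step 6

Remark on the reading of the target: in labdane numbering the SMILES corresponds to (4S,5S,6R,8S,9S,10R). This is an ent-labdane, the mirror image of a normal labdane with 6α-OH, 8α-OH and a 4α-CH2OAc group.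

Convention: "C20 face" is the decalin face that carries the angular methyl C20, and "H5 face" is the opposite face. In the target, C17, C19 and C20 are axial on the C20 face and H5 and H9 are axial on the H5 face. C18, 6-OH and 8-OH are equatorial (H5 face) and C11 is equatorial.

Assumption: chloroprene is used as the stabilized commercial solution. Phosphine ligands are left out of the SMILES of 11 and 12.

## Route

Step 1
Reactants: 1 methyl propiolate
Product: 2 methyl (Z)-3-iodoacrylate
Conditions: NaI, AcOH, 70 °C
Reagents that add atoms: sodium iodide, [Na+].[I-]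
Why: Conjugate hydroiodination of an ynoate, in which iodide adds to the β-carbon and the allenolate is protonated anti to iodine under kinetic control at this temperature, should give the Z-iodoacrylate that a cis ring alkene requires.

Step 2
Reactants: 2 methyl (Z)-3-iodoacrylate
Product: 3 (Z)-3-iodoprop-2-en-1-ol
Conditions: i-Bu2AlH (2.2 equiv), CH2Cl2, −78 to 0 °C
Reagents that add atoms: none
Why: Ester-to-alcohol reduction with an aluminium hydride at low temperature touches neither the carbon–iodine bond nor the Z geometry.

Step 3
Reactants: 3 (Z)-3-iodoprop-2-en-1-ol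
Product: 4 (Z)-3-bromo-1-iodoprop-1-ene
Conditions: CBr4, PPh3, CH2Cl2, 0 °C
Reagents that add atoms: tetrabromomethane, BrC(Br)(Br)Br
Why: The Appel reaction displaces the oxyphosphonium ion by SN2 under neutral conditions, so the allylic system is neither transposed nor isomerized.

Step 4
Reactants: 5 (S)-(+)-carvone
Product: 7 (5S)-6-methylcarvone (C6 epimers), via lithium dienolate 6 (not isolated)
Conditions: i-Pr2NLi, THF, −78 °C; MeI, −78 to 0 °C
Reagents that add atoms: iodomethane, CI
Why: Kinetic α′-deprotonation at the only CH2 next to the carbonyl (future C10) followed by SN2 methylation brings in C20, and the epimer mixture at the new centre is erased by the enolization of step 5.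

Step 5
Reactants: 7 (5S)-6-methylcarvone; 4 (Z)-3-bromo-1-iodoprop-1-ene
Product: 9 (5R,6R)-6-[(Z)-3-iodoallyl]-6-methylcarvone, via lithium enolate 8 (not isolated)
Conditions: i-Pr2NLi (1.05 equiv), THF, −78 to 0 °C; DMPU, 4, −78 °C to rt
Reagents that add atoms: (Z)-3-bromo-1-iodoprop-1-ene 4, BrC/C=C\I
Why: In this enolate alkylation with a reactive allylic bromide the isopropenyl group on C5 of 8 sits pseudo-axial to avoid allylic strain and shields one face, so 4 should enter anti to it, which places C1 trans and the methyl C20 cis to C4 and thereby sets quaternary C10.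

Step 6
Reactants: 9 (5R,6R)-6-[(Z)-3-iodoallyl]-6-methylcarvone; 10 bis(pinacolato)diboron
Product: 13 C18 pinacolboronate of the trans-fused 2,7-dien-9-one, via alkenylpalladium iodide 11 (not isolated), via neopentylpalladium iodide 12 (not isolated)
Conditions: Pd(OAc)2 (5 mol %), PPh3 (15 mol %), KOAc (3 equiv), 10 (2 equiv), 1,4-dioxane, 80 °C
Reagents that add atoms: bis(pinacolato)diboron 10, CC1(C)OB(OC1(C)C)B1OC(C)(C)C(C)(C)O1
Why: Zerovalent palladium (formed in the flask from Pd(OAc)2 and PPh3) inserts into the C3–iodine bond of 9 with retention of the Z geometry to give 11, the isopropenyl group then undergoes intramolecular syn-carbopalladation to give neopentyl complex 12, and acetate-assisted transmetalation with 10 followed by carbon–boron reductive elimination releases 13 and the catalyst. The closest known reaction type is the domino Mizoroki–Heck cyclization/borylation of aryl iodides and of (Z)-1-iodo-1,6-dienes that carry a 1,1-disubstituted alkene, of which 9 is a new carbocyclic member. Ring A (C1, C2, C3, C4, C5, C10) closes in the 6-exo-trig mode, C3 bonding to the inner alkene carbon C4 and palladium moving to the terminal carbon C18, while the 7-endo mode would have to put palladium on a tertiary carbon. C4, the only new stereocentre, is controlled by C5 and C10: their trans-diequatorial side chains allow only a trans-fused half-chair, and the four-centre transition state needs C4=C18 coplanar with the C3–Pd bond, which lies in the plane of the C1–C2=C3 unit, so that C18 ends pseudo-equatorial and the methyl C19 axial on the C20 face. The step needs insertion into the isopropenyl group and not into C7=C8, and ring closure before boron capture; the first is secured because the enone alkene is trisubstituted and within reach only from the diaxial conformer through a bridged bicyclo[3.3.1] transition state, the second because insertion within 11 is intramolecular and helped by the quaternary C10, whereas transmetalation with 10 is bimolecular and slow. Complex 12 has no β-hydrogen since C4 is quaternary, and its C4–C18 bond is held close to the nodal plane of the C2=C3 π bond by the rigid trans fusion, so that the 3-exo return onto that alkene has poor overlap and an excess of 10 should intercept 12 first.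

Step 7
Reactants: 13 C18 pinacolboronate of the 2,7-dien-9-one
Product: 14 18-hydroxy-2,7-dien-9-one
Conditions: NaBO3·4H2O, THF/H2O, 0 °C to rt
Reagents that add atoms: sodium perborate (hydrate water omitted), [Na+].[Na+].O[B-]1(O)OO[B-](O)(O)OO1
Why: The C–B bond is oxidized by 1,2-migration of C18 from boron to a peroxide oxygen, and the weakly basic perborate is chosen because alkaline H2O2 would also epoxidize the C7=C8 enone in a Weitz–Scheffer reaction.

Step 8
Reactants: 14 18-hydroxy-2,7-dien-9-one
Product: 15 18-OTBS 2,7-dien-9-one
Conditions: TBSCl, imidazole, DMF, rt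
Reagents that add atoms: tert-butyldimethylsilyl chloride, CC(C)(C)[Si](C)(C)Cl
Why: This is a standard silylation of a primary neopentyl alcohol, and a silyl ether is used instead of the final acetate because the ylide, basic peroxide and hydride steps ahead would cleave an ester at C18.

Step 9
Reactants: 15 18-OTBS 2,7-dien-9-one
Product: 16 18-OTBS 7-en-9-one
Conditions: 2-nitrobenzenesulfonylhydrazide (excess), Et3N, CH2Cl2, rt
Reagents that add atoms: none
Why: Diimide reduction is a concerted syn transfer of H2 that is fast for the cis-disubstituted, unpolarized C2=C3 bond and slow for the trisubstituted, electron-poor C7=C8 bond, so ring A is saturated before any allylic oxidation.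

Step 10
Reactants: 16 18-OTBS 7-en-9-one
Product: 17 C9 spiro vinyl oxirane (C11 on the H5 face; O on the C20 face)
Conditions: Me3SI, NaH, DMSO/THF, 0 °C to rt
Reagents that add atoms: trimethylsulfonium iodide, C[S+](C)C.[I-]
Why: In this Corey–Chaykovsky epoxidation the unstabilized sulfonium ylide adds 1,2 and irreversibly to the enone carbonyl from the H5 face, because the axial methyl C20 on the neighbouring C10 blocks the other face, so C11 lies on the H5 face and the oxygen on the C20 face of C9.

Step 11
Reactants: 17 C9 spiro vinyl oxirane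
Product: 18 18-OTBS 7-en-11-ol (H9 on the H5 face)
Conditions: Pd2(dba)3·CHCl3 (2.5 mol %), n-Bu3P (10 mol %), HCO2H, Et3N, 1,4-dioxane, rt
Reagents that add atoms: none
Why: In this palladium-catalysed formate hydrogenolysis of an alkenyl oxirane, zerovalent palladium ionizes the allylic C9–O bond from the face opposite to oxygen (the H5 face), formate on palladium loses CO2, and the hydride passes from the metal to the more substituted allyl terminus C9 on that same face, which should give the 7-ene, the C11 alcohol and H9 on the H5 face with C11 equatorial.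

Step 12
Reactants: 18 18-OTBS 7-en-11-ol
Product: 19 11-pivalate of 18
Conditions: PivCl, pyridine, DMAP (cat), CH2Cl2, 0 °C to rt
Reagents that add atoms: pivaloyl chloride, CC(C)(C)C(=O)Cl
Why: Acylation of the primary C11 alcohol gives a pivalate that withstands chromium oxidation, basic peroxide and SmI2 and can later be removed by hydride without touching silyl ethers.

Step 13
Reactants: 19 11-pivalate
Product: 20 7-en-6-one
Conditions: CrO3, 3,5-dimethylpyrazole, CH2Cl2, −20 °C
Reagents that add atoms: chromium trioxide, O=[Cr](=O)=O
Why: Allylic oxidation with the CrO3–3,5-dimethylpyrazole complex turns the only allylic CH2 of the trisubstituted 7-ene (C6) into the enone carbonyl, as in the conversion of 5-ene steroids into 7-ketones.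

Step 14
Reactants: 20 7-en-6-one
Product: 21 7,8-epoxy-6-one (epoxide on the H5 face)
Conditions: 30% H2O2, NaOH (cat), MeOH, 0 °C to rt
Reagents that add atoms: hydrogen peroxide, OO
Why: In this Weitz–Scheffer epoxidation hydroperoxide adds to C8 from the H5 face because C20 (1,3-diaxial to C8) and C11 crowd the other face, which sets the C8–O bond on the H5 face with C17 axial, while C5, although α to the ketone, keeps its thermodynamically preferred trans-fused configuration.

Step 15
Reactants: 21 7,8-epoxy-6-one
Product: 23 6,8-diol (both OH equatorial on the H5 face), via aldol 22 (not isolated)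
Conditions: SmI2 (2.5 equiv), THF/MeOH, −90 °C; then SmI2 (5 equiv), H2O, Et3N, −78 °C to rt
Reagents that add atoms: none
Why: Two electron-transfer reductions run in one flask, in which SmI2 first cleaves the C7–O bond α to the ketone to give aldol 22 with the C8–O bond untouched and the stronger SmI2–H2O–amine reductant then takes the C6 ketone through its ketyl to the equatorial alcohol, the thermodynamically controlled outcome of such reductions, whereas hydride reagents would attack from the open H5 face and give the axial epimer crowded by C17, C19 and C20.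

Step 16
Reactants: 23 6,8-diol
Product: 24 6,8-bis-TES ether
Conditions: TESOTf, 2,6-lutidine, CH2Cl2, 0 °C to rt
Reagents that add atoms: triethylsilyl triflate, CC[Si](CC)(CC)OS(=O)(=O)C(F)(F)F
Why: Silylation with a silyl triflate is strong enough for the tertiary C8 alcohol as well as the hindered C6 alcohol and masks the β-hydroxy group that would open retro-aldol and elimination pathways once C11 is an aldehyde.

Step 17
Reactants: 24 6,8-bis-TES ether
Product: 25 C11 alcohol
Conditions: i-Bu2AlH (2.5 equiv), CH2Cl2, −78 °C
Reagents that add atoms: none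
Why: Reductive ester cleavage by an aluminium hydride at low temperature frees only the C11 alcohol, since the three silyl ethers are inert to this reagent.

Step 18
Reactants: 25 C11 alcohol
Product: 26 C11 aldehyde
Conditions: Dess–Martin periodinane, pyridine, CH2Cl2, 0 °C to rt
Reagents that add atoms: none
Why: Dess–Martin oxidation under buffered conditions gives the aldehyde without epimerization, its formyl group already being in the favoured equatorial position on C9.

Step 19
Reactants: 26 C11 aldehyde
Product: 27 C11=C12 vinyl compound
Conditions: Ph3PCH3Br, KOt-Bu, THF, 0 °C to rt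
Reagents that add atoms: methyltriphenylphosphonium bromide, C[P+](c1ccccc1)(c1ccccc1)c1ccccc1.[Br-]
Why: Wittig methylenation with the small non-stabilized ylide supplies C12, and E1cB loss of the C8 silyloxy group is held back because the equatorial C8–O bond is nearly orthogonal to the π system of a C9 enolate.

Step 20
Reactants: 27 C11=C12 vinyl compound; 28 chloroprene
Product: 30 trisilylated labda-13(16),14-diene, via B-alkyl-9-BBN 29 (not isolated)
Conditions: 9-BBN-H, THF, rt to 60 °C; then 28 (excess), Pd(OAc)2 (5 mol %), SPhos (10 mol %), K3PO4 (aq), THF/DMF, BHT, 40 °C, sealed tube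
Reagents that add atoms: chloroprene 28, C=CC(Cl)=C; 9-borabicyclo[3.3.1]nonane (its boron stays only in 29), B1C2CCCC1CCC2
Why: Anti-Markovnikov hydroboration of the only alkene places boron on C12, and B-alkyl Suzuki–Miyaura coupling of 29 with the alkenyl chloride under a dialkylbiarylphosphine–palladium catalyst forms C12–C13 with the 2-substituted 1,3-diene already in place.

Step 21
Reactants: 30 trisilylated labda-13(16),14-diene
Product: 31 6,8,18-triol
Conditions: Bu4NF (excess), THF, rt to 40 °C
Reagents that add atoms: none
Why: Fluoride-mediated desilylation removes all three silyl groups under non-acidic conditions that spare the diene and the tertiary alcohol.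

Step 22
Reactants: 31 6,8,18-triol
Product: 32 target CNP0317825.1
Conditions: AcCl (1.1 equiv), 2,4,6-collidine, CH2Cl2, −78 °C
Reagents that add atoms: acetyl chloride, CC(=O)Cl
Why: In this chemoselective acylation at low temperature with a hindered pyridine base the primary C18 alcohol should react well before the hindered secondary C6 alcohol and the tertiary C8 alcohol, which gives the monoacetate.

## Compound list

1 | methyl propiolate | C#CC(=O)OC | starting material
2 | methyl (Z)-3-iodoacrylate | COC(=O)/C=C\I | intermediate
3 | (Z)-3-iodoprop-2-en-1-ol | OC/C=C\I | intermediate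
4 | (Z)-3-bromo-1-iodoprop-1-ene | BrC/C=C\I | intermediate
5 | (S)-(+)-carvone | O=C1C[C@@H](C(C)=C)CC=C1C | starting material
6 | lithium cross-conjugated dienolate of 5 | [Li+].[O-]C1=C[C@@H](C(C)=C)CC=C1C | intermediate
7 | (5S)-2,6-dimethyl-5-(prop-1-en-2-yl)cyclohex-2-en-1-one (6-methylcarvone, both C6 epimers) | O=C1C(C)[C@@H](C(C)=C)CC=C1C | intermediate
8 | lithium enolate of 7 | [Li+].[O-]C1=C(C)[C@@H](C(C)=C)CC=C1C | intermediate
9 | (5R,6R)-6-[(Z)-3-iodoprop-2-en-1-yl]-2,6-dimethyl-5-(prop-1-en-2-yl)cyclohex-2-en-1-one; iodoallyl trans and methyl cis to the isopropenyl group | O=C1[C@](C)(C/C=C\I)[C@@H](C(C)=C)CC=C1C | intermediate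
10 | bis(pinacolato)diboron | CC1(C)OB(OC1(C)C)B1OC(C)(C)C(C)(C)O1 | starting material
11 | (Z)-alkenylpalladium iodide from 9 (Pd on C3) | O=C1[C@](C)(C/C=C\[Pd]I)[C@@H](C(C)=C)CC=C1C | intermediate
12 | neopentylpalladium iodide (Pd on C18, ring A closed) | O=C1[C@]2(C)CC=C[C@](C)(C[Pd]I)[C@H]2CC=C1C | intermediate
13 | trans-fused decalin with C9 ketone, C7=C8 (C17 on C8), C2=C3, C20 on C10, C19 axial (C20 face) and CH2Bpin (C18) equatorial on C4 | O=C1[C@]2(C)CC=C[C@](C)(CB3OC(C)(C)C(C)(C)O3)[C@H]2CC=C1C | intermediate
14 | as 13 with C18 as CH2OH | O=C1[C@]2(C)CC=C[C@](C)(CO)[C@H]2CC=C1C | intermediate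
15 | as 14 with C18 as CH2OTBS | O=C1[C@]2(C)CC=C[C@](C)(CO[Si](C)(C)C(C)(C)C)[C@H]2CC=C1C | intermediate
16 | as 15 with ring A saturated (7-en-9-one) | O=C1[C@]2(C)CCC[C@](C)(CO[Si](C)(C)C(C)(C)C)[C@H]2CC=C1C | intermediate
17 | C9 spiro-oxirane of 16, CH2 (C11) on the H5 face, O on the C20 face, 7-ene kept | O1C[C@@]12[C@]3(C)CCC[C@](C)(CO[Si](C)(C)C(C)(C)C)[C@H]3CC=C2C | intermediate
18 | 18-OTBS 7-en-11-ol, H9 axial on the H5 face, CH2OH equatorial | OC[C@H]1[C@]2(C)CCC[C@](C)(CO[Si](C)(C)C(C)(C)C)[C@H]2CC=C1C | intermediate
19 | 11-pivalate of 18 | CC(C)(C)C(=O)OC[C@H]1[C@]2(C)CCC[C@](C)(CO[Si](C)(C)C(C)(C)C)[C@H]2CC=C1C | intermediate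
20 | 11-OPiv, 18-OTBS 7-en-6-one | CC(C)(C)C(=O)OC[C@H]1[C@]2(C)CCC[C@](C)(CO[Si](C)(C)C(C)(C)C)[C@H]2C(=O)C=C1C | intermediate
21 | 7,8-epoxy-6-one, epoxide oxygen on the H5 face, C17 on the C20 face | CC(C)(C)C(=O)OC[C@H]1[C@]2(C)CCC[C@](C)(CO[Si](C)(C)C(C)(C)C)[C@H]2C(=O)[C@@H]3O[C@]13C | intermediate
22 | 8-hydroxy-6-one (aldol), 8-OH equatorial on the H5 face | CC(C)(C)C(=O)OC[C@H]1[C@]2(C)CCC[C@](C)(CO[Si](C)(C)C(C)(C)C)[C@H]2C(=O)C[C@]1(C)O | intermediate
23 | 6,8-diol, both OH equatorial on the H5 face | CC(C)(C)C(=O)OC[C@H]1[C@]2(C)CCC[C@](C)(CO[Si](C)(C)C(C)(C)C)[C@H]2[C@H](O)C[C@]1(C)O | intermediate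
24 | 6,8-bis(triethylsilyl) ether of 23 | CC(C)(C)C(=O)OC[C@H]1[C@]2(C)CCC[C@](C)(CO[Si](C)(C)C(C)(C)C)[C@H]2[C@H](O[Si](CC)(CC)CC)C[C@]1(C)O[Si](CC)(CC)CC | intermediate
25 | C11 alcohol (6,8-bis-OTES, 18-OTBS) | OC[C@H]1[C@]2(C)CCC[C@](C)(CO[Si](C)(C)C(C)(C)C)[C@H]2[C@H](O[Si](CC)(CC)CC)C[C@]1(C)O[Si](CC)(CC)CC | intermediate
26 | C11 aldehyde, CHO equatorial on C9 | O=C[C@H]1[C@]2(C)CCC[C@](C)(CO[Si](C)(C)C(C)(C)C)[C@H]2[C@H](O[Si](CC)(CC)CC)C[C@]1(C)O[Si](CC)(CC)CC | intermediate
27 | C9 vinyl compound (C11=C12) | C=C[C@H]1[C@]2(C)CCC[C@](C)(CO[Si](C)(C)C(C)(C)C)[C@H]2[C@H](O[Si](CC)(CC)CC)C[C@]1(C)O[Si](CC)(CC)CC | intermediate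
28 | chloroprene (2-chlorobuta-1,3-diene) | C=CC(Cl)=C | starting material
29 | B-(C12-alkyl)-9-borabicyclo[3.3.1]nonane | C1CC2CCCC(C1)B2CC[C@H]3[C@]4(C)CCC[C@](C)(CO[Si](C)(C)C(C)(C)C)[C@H]4[C@H](O[Si](CC)(CC)CC)C[C@]3(C)O[Si](CC)(CC)CC | intermediate
30 | 6,8-bis-OTES, 18-OTBS ent-labda-13(16),14-diene | C=CC(=C)CC[C@H]1[C@]2(C)CCC[C@](C)(CO[Si](C)(C)C(C)(C)C)[C@H]2[C@H](O[Si](CC)(CC)CC)C[C@]1(C)O[Si](CC)(CC)CC | intermediate
31 | ent-labda-13(16),14-diene-6,8,18-triol | C=CC(=C)CC[C@H]1[C@]2(C)CCC[C@](C)(CO)[C@H]2[C@H](O)C[C@]1(C)O | intermediate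
32 | CNP0317825.1, (4S,5S,6R,8S,9S,10R)-6,8-dihydroxylabda-13(16),14-dien-18-yl acetate | C=CC(=C)CC[C@H]1[C@]2(C)CCC[C@](C)(COC(C)=O)[C@H]2[C@H](O)C[C@]1(C)O | target

## Summary

**Where each stereocentre is set:** C5 is bought, C10 is set in step 5 and C4 in step 6. C9 is set in steps 10 and 11, C8 in step 14 and C6 in step 15.

**Carbon sources:**

| Source | Carbons supplied |
|---|---|
| carvone | C4–C10, C17, C18, C19 |
| MeI | C20 |
| bromide 4 | C1–C3 |
| Me3SI | C11 |
| Ph3PCH3Br | C12 |
| chloroprene | C13–C16 |

**Total step count:** 22.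

**Longest linear sequence:** 21 (steps 1–3 and 5–22, from methyl propiolate). From carvone it is 19.

## Three steps most likely to fail

**Risk at step 6.**
- The diboron may capture 11 before ring closure (plain Miyaura borylation).
- Transmetalation at the hindered neopentyl centre of 12 may be too slow.
- 12 may add back onto C2=C3 in the 3-exo mode and then lose a β-hydride.

The fallback separates ring closure from heteroatom capture. It sets out from 9. The known palladium-catalysed iodine-transfer cycloisomerization of (Z)-1-iodo-1,6-dienes (Pd(OAc)2, dppf, toluene, 110 °C) needs no external trap. It should close the same C3–C4 bond and end by carbon–iodine reductive elimination to the neopentyl iodide F1. Diimide, as in step 9, then saturates C2=C3 to give the saturated iodide F2, so that a later C18 radical has no homoallylic alkene to migrate onto. Radical hydroxylation (Bu3SnH, air, toluene, 60 °C) gives the 18-hydroxy-7-en-9-one F3. Silylation as in step 8 returns to the route at 16.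

**Risk at step 11.**
- Hydride may be delivered to the less hindered allyl terminus C7, which moves the alkene to C8=C9.
- β-Hydride elimination may give a dienol.
- Ionization of the poorly aligned spiro C–O bond may be sluggish.

The fallback replaces metal-hydride delivery by a cationic hydride shift under thermodynamic control at C9. It sets out from 17. A Meinwald rearrangement (MgBr2·OEt2, Et2O/CH2Cl2, −20 °C) should give the β,γ-unsaturated aldehyde F4. Its enolizable C9 centre settles with the formyl group equatorial. NaBH4 in MeOH at 0 °C reduces it and the route is rejoined at 18.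

**Risk at step 15.**
- Facial selectivity in the protonation at C6 may be poor.
- Aldol 22 may suffer retro-aldol cleavage or dehydration in the amine-containing second stage.

The fallback replaces electron transfer by reversible hydride transfer on a protected aldol. The reaction is stopped after its first stage and 22 is isolated. TESOTf with 2,6-lutidine gives the 8-O-TES ketone F5. Meerwein–Ponndorf–Verley reduction with Al(Oi-Pr)3 in i-PrOH/toluene at reflux, with a trace of acetone, equilibrates the carbinol centre toward the equatorial 6-alcohol F6. A second silylation with TESOTf returns to the route at 24.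

## Further compounds

F1 | step 6 | C18 iodide of the trans-fused 2,7-dien-9-one | O=C1[C@]2(C)CC=C[C@](C)(CI)[C@H]2CC=C1C
F2 | step 6 | C18 iodide of the 7-en-9-one (ring A saturated) | O=C1[C@]2(C)CCC[C@](C)(CI)[C@H]2CC=C1C
F3 | step 6 | 18-hydroxy-7-en-9-one | O=C1[C@]2(C)CCC[C@](C)(CO)[C@H]2CC=C1C
F4 | step 11 | 18-OTBS 7-en-11-al, CHO equatorial on C9 | O=C[C@H]1[C@]2(C)CCC[C@](C)(CO[Si](C)(C)C(C)(C)C)[C@H]2CC=C1C
F5 | step 15 | 8-O-TES ether of aldol 22 | CC(C)(C)C(=O)OC[C@H]1[C@]2(C)CCC[C@](C)(CO[Si](C)(C)C(C)(C)C)[C@H]2C(=O)C[C@]1(C)O[Si](CC)(CC)CC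
F6 | step 15 | equatorial 6-alcohol with 8-O-TES | CC(C)(C)C(=O)OC[C@H]1[C@]2(C)CCC[C@](C)(CO[Si](C)(C)C(C)(C)C)[C@H]2[C@H](O)C[C@]1(C)O[Si](CC)(CC)CC
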